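**Retrosynthetic overview**

1. The target is reached from its C3‑O‑silyl ether; the C2' acetate is installed last with Mitsunobu inversion, the C6 acetate comes from opening a temporary seven‑membered silaketal that joins O–C6 to O–C2', and C2–H comes from desulfonylation.
2. Key disconnection: the cyclohexa‑1,4‑diene is made from a cis‑3,4‑dioxygenated 1‑methoxycyclobutene and a tethered alkynyl sulfone. Alkoxide‑triggered conrotatory opening of the four‑membered ring, silicon tethering and intramolecular Diels–Alder closure insert C1≡C2 into the cyclobutene C3–C6 bond (four‑ to six‑membered ring) and set both ring C=C bonds and both ring stereocentres.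
3. Enabling feature: C3 and C6 are oxygen‑bearing sp3 carbons para to each other in a 1,4‑diene (alkyne + 1,4‑dioxydiene retron); C3–C4=C5(OMe)–C6 is a squarate‑derived C4 unit; the side‑chain C2' oxygen lies 1,4 to the C6 oxygen, so one silicon atom bridges them and relays the C2' chirality.
4. Fragments: the cyclobutenol comes from dimethyl squarate (3 steps); the chlorosilane comes from (S)‑epichlorohydrin and decylmagnesium bromide (4 steps).
5. Ring order: four‑membered ring (from squarate) → six‑membered carbocycle and temporary seven‑membered silaketal together in the key step → silaketal opened afterwards.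

Key step: step 8

Remark on numbering and stereochemistry: ring carbons are numbered as in the target (C1 bears the side chain, C3 the hydroxyl, C5 the methoxy, C6 the acetoxy; side chain C1', C2'). The four‑membered‑ring compounds are racemic (one enantiomer drawn) because their stereocentres are erased at the diene stage. The side chain is carried as its (S)‑epimer because the final acetate is installed with inversion. All ring intermediates are acid‑labile, so chromatography on Et3N‑deactivated silica is assumed.

**Route**

Step 1
Reactants: 1 dimethyl squarate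
Product: 3 3-methoxycyclobut-3-ene-1,2-dione, via 4-hydroxy-2,3-dimethoxycyclobut-2-en-1-one 2 (not isolated)
Conditions: LiAlH(O-t-Bu)3 (1.05 equiv), THF, −78 °C; then 6 M HCl, CH2Cl2, rt
Reagents that add atoms: water, O
Why: Hydride adds 1,2 to one carbonyl of the squaric ester, and acid then drives the allylic transposition with loss of methanol (partial reduction/acid hydrolysis of a squaric ester, the standard semisquarate synthesis).

Step 2
Reactants: 3 3-methoxycyclobut-3-ene-1,2-dione
Product: 4 cis-3-methoxycyclobut-3-ene-1,2-diol (racemic)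
Conditions: i-Bu2AlH (2.5 equiv), CH2Cl2, −78 °C; aq KNaC4H4O6 work-up
Reagents that add atoms: none
Why: 1,2‑Reduction of both carbonyls (ketone first, vinylogous ester second); the second hydride should arrive anti to the bulky aluminoxy group on the neighbouring carbon, which gives the cis diol (substrate‑controlled carbonyl reduction).

Step 3
Reactants: 4 cis-3-methoxycyclobut-3-ene-1,2-diol
Product: 5 cis-2-methoxy-4-(triisopropylsilyloxy)cyclobut-2-en-1-ol (racemic)
Conditions: i-Pr3SiCl (1.05 equiv), imidazole, DMF, 0 °C
Reagents that add atoms: triisopropylsilyl chloride, CC(C)[Si](Cl)(C(C)C)C(C)C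
Why: The bulky silyl chloride should select the less hindered, more nucleophilic hydroxyl flanked by CH= rather than by C(OMe)= (regioselective monosilylation of a diol), leaving the future C6–OH free.

Step 4
Reactants: 6 (S)-epichlorohydrin; 7 decylmagnesium bromide
Product: 8 (S)-1-chlorotridecan-2-ol
Conditions: CuI (10 mol %), THF, −40 to 0 °C
Reagents that add atoms: none
Why: Copper‑catalysed Grignard opening of the epoxide at its unsubstituted carbon (SN2) leaves the stereocentre untouched.

Step 5
Reactants: 8 (S)-1-chlorotridecan-2-ol
Product: 10 (S)-pentadec-1-yn-4-ol, via (S)-2-undecyloxirane 9 (not isolated)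
Conditions: LiC≡CH·H2NCH2CH2NH2 (3 equiv), DMSO, 10 °C to rt
Reagents that add atoms: lithium acetylide (ethylenediamine complex), [Li+].[C-]#C
Why: Base closes the chlorohydrin to the terminal epoxide and acetylide opens it at the CH2 terminus (epoxide alkynylation), neither event touching the stereocentre.

Step 6
Reactants: 10 (S)-pentadec-1-yn-4-ol
Product: 12 (S)-1-(p-tolylsulfonyl)pentadec-1-yn-4-ol, via (E)-iodovinyl sulfone 11 (not isolated)
Conditions: 4-MeC6H4SO2Na, I2, EtOAc/H2O, rt; then K2CO3, acetone, 50 °C
Reagents that add atoms: sodium p-toluenesulfinate, Cc1ccc(cc1)S(=O)[O-].[Na+]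
Why: Iodosulfonylation of the terminal alkyne followed by dehydroiodination is the standard route to 1‑alkynyl sulfones; the sulfone activates and polarises the alkyne for step 8 and is removed in step 9.

Step 7
Reactants: 12 (S)-1-(p-tolylsulfonyl)pentadec-1-yn-4-ol
Product: 13 chloro(diisopropyl)silyl ether of 12
Conditions: i-Pr2SiCl2 (3 equiv), imidazole, CH2Cl2, 0 °C; excess silane removed in vacuo
Reagents that add atoms: dichlorodiisopropylsilane, CC(C)[Si](Cl)(Cl)C(C)C
Why: Slow addition of the alcohol to excess dichlorosilane gives the monoalkoxychlorosilane (first half of a mixed silaketal synthesis).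

Step 8
Reactants: 5 cis-2-methoxy-4-(triisopropylsilyloxy)cyclobut-2-en-1-ol; 13 chloro(diisopropyl)silyl ether of 12
Product: 17 sulfonyl cyclohexa-1,4-diene silaketal (3R,6S,2'S), via potassium alkoxide 14 (not isolated), via potassium dienolate 15 (not isolated), via tethered dienyne 16 (not isolated)
Conditions: KN(SiMe3)2 (1.0 equiv), THF/PhMe, −78 to 0 °C; then 13, −78 °C to rt; then 50 °C
Reagents that add atoms: none
Why: KN(SiMe3)2 deprotonates the free C6–OH, and the alkoxide switches on a conrotatory 4π opening of the otherwise thermally stable cis‑cyclobutene (the known alkoxide acceleration of cyclobutene and benzocyclobutene opening); O− rotates outward and forces the C3 silyloxy group inward, so both enantiomers of racemic 5 converge on one achiral dienolate 15. O‑Silylation by 13 gives dienyne 16, which closes by a normal‑electron‑demand intramolecular Diels–Alder reaction (closest known types: silicon‑tethered intramolecular Diels–Alder reactions and alkynyl sulfones as acetylene‑equivalent dienophiles), so that overall C1≡C2 is inserted into the former C3–C6 σ bond of the four‑membered ring, a four‑to‑six ring expansion. Ring closures: the carbocycle by suprafacial [4+2] formation of C6–C1 and C3–C2, the seven‑membered dioxasilepane as the tether ring fused across C6–C1. Stereocentres: C3 relative to C6 is set by the diene geometry (one oxygen outside, one inside, suprafacial addition, hence trans); the absolute sense is set by C2', whose undecyl group should sit pseudo‑equatorial in a chair‑like tether that folds away from the C5 methoxy group (the cis‑4,7‑disubstituted silaketal), so that (S)‑C2' exposes the diene face leading to the (3S,6S) arrangement of the target. Regiochemistry is secured twice, by the tether and by polarity (C6, the terminus pushed by OMe and by the remote silyloxy group, attacks the sulfone β‑carbon C1). The step needs torquoselectivity (secured by O−), O‑silylation rather than C‑attack (hard, hindered chlorosilane at −78 °C) and a concerted cycloaddition (weakly polar medium, no Lewis acid).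

Step 9
Reactants: 17 sulfonyl cyclohexa-1,4-diene silaketal
Product: 18 cyclohexa-1,4-diene silaketal (3S,6S,2'S)
Conditions: n-BuMgCl (3 equiv), Pd(acac)2 (5 mol %), THF, 0 °C to rt
Reagents that add atoms: none
Why: Palladium‑catalysed hydrogenolysis of a vinylic sulfone by a Grignard reagent bearing β‑hydrogens (C–S oxidative addition, transmetalation, β‑hydride elimination, C–H reductive elimination) replaces the sulfonyl group by hydrogen without moving the double bond.

Step 10
Reactants: 18 cyclohexa-1,4-diene silaketal
Product: 19 C6 acetate C2' diisopropyl(methyl)silyl ether (3S,6S,2'S)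
Conditions: MeLi (1.1 equiv), THF, −78 to −20 °C; then Ac2O, −78 °C to rt
Reagents that add atoms: methyllithium, [Li]C; acetic anhydride, CC(=O)OC(C)=O
Why: Methyllithium attacks the dialkoxysilane and should expel the better leaving alkoxide (the more acidic, doubly allylic C6–O), which acetic anhydride acetylates in the same flask (nucleophilic opening of a cyclic silyl acetal, then O‑acylation).

Step 11
Reactants: 19 C6 acetate C2' diisopropyl(methyl)silyl ether
Product: 20 C6 acetate C2' alcohol (3S,6S,2'S)
Conditions: Bu4NF, AcOH (1:1), THF, −20 °C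
Reagents that add atoms: none
Why: Buffered fluoride should remove the less hindered dialkylmethylsilyl ether of a simple secondary alcohol much faster than the triisopropylsilyl ether (selective desilylation).

Step 12
Reactants: 20 C6 acetate C2' alcohol
Product: 21 C3 silyl ether of the target (3S,6S,2'R)
Conditions: AcOH, PPh3, i-PrO2CN=NCO2i-Pr, PhMe, 0 °C to rt
Reagents that add atoms: acetic acid, CC(=O)O
Why: Mitsunobu reaction of the only free hydroxyl with acetic acid installs the second acetate with SN2 inversion, turning (S)‑C2' into the required (R)‑C2' while the ionisation‑prone C3 oxygen stays silylated.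

Step 13
Reactants: 21 C3 silyl ether of the target
Product: 22 target, (R)-1-[(3S,6S)-6-acetoxy-3-hydroxy-5-methoxycyclohexa-1,4-dien-1-yl]tridecan-2-yl acetate
Conditions: Bu4NF, AcOH (1:1), THF, 0 °C to rt
Reagents that add atoms: none
Why: Buffered fluoride cleaves the Si–O bond without acid or strong base, so the 3‑methoxy‑allylic alcohol, the doubly allylic acetate and the 1,4‑diene should survive (silyl ether deprotection).

**Compound list**

1 | dimethyl squarate (3,4-dimethoxycyclobut-3-ene-1,2-dione) | COC1=C(OC)C(=O)C1=O | starting material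
2 | 4-hydroxy-2,3-dimethoxycyclobut-2-en-1-one (racemic) | COC1=C(OC)C(=O)C1O | intermediate (not isolated)
3 | 3-methoxycyclobut-3-ene-1,2-dione | COC1=CC(=O)C1=O | intermediate
4 | cis-3-methoxycyclobut-3-ene-1,2-diol (racemic, rel-(1S,2S)) | O[C@H]1C=C(OC)[C@H]1O | intermediate
5 | cis-2-methoxy-4-(triisopropylsilyloxy)cyclobut-2-en-1-ol (racemic, rel-(1S,4S); free OH next to C–OMe) | CC(C)[Si](C(C)C)(C(C)C)O[C@H]1C=C(OC)[C@H]1O | intermediate
6 | (S)-epichlorohydrin | ClC[C@@H]1CO1 | starting material
7 | decylmagnesium bromide | CCCCCCCCCC[Mg]Br | starting material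
8 | (S)-1-chlorotridecan-2-ol | CCCCCCCCCCC[C@@H](CCl)O | intermediate
9 | (S)-2-undecyloxirane | CCCCCCCCCCC[C@H]1CO1 | intermediate (not isolated)
10 | (S)-pentadec-1-yn-4-ol | CCCCCCCCCCC[C@@H](CC#C)O | intermediate
11 | (S,E)-2-iodo-1-(p-tolylsulfonyl)pentadec-1-en-4-ol | CCCCCCCCCCC[C@@H](C/C(I)=C\S(=O)(=O)c1ccc(C)cc1)O | intermediate (not isolated)
12 | (S)-1-(p-tolylsulfonyl)pentadec-1-yn-4-ol | CCCCCCCCCCC[C@@H](CC#CS(=O)(=O)c1ccc(C)cc1)O | intermediate
13 | chloro(diisopropyl){[(S)-1-(p-tolylsulfonyl)pentadec-1-yn-4-yl]oxy}silane | CCCCCCCCCCC[C@@H](CC#CS(=O)(=O)c1ccc(C)cc1)O[Si](Cl)(C(C)C)C(C)C | intermediate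
14 | potassium alkoxide of 5 (racemic) | CC(C)[Si](C(C)C)(C(C)C)O[C@H]1C=C(OC)[C@H]1[O-].[K+] | intermediate (not isolated)
15 | potassium (1Z,3Z)-2-methoxy-4-(triisopropylsilyloxy)buta-1,3-dien-1-olate (O− outside, i.e. trans to C3; silyloxy inside, i.e. cis to C2) | [K+].[O-]/C=C(OC)/C=C\O[Si](C(C)C)(C(C)C)C(C)C | intermediate (not isolated)
16 | diisopropyl{[(1Z,3Z)-2-methoxy-4-(triisopropylsilyloxy)buta-1,3-dien-1-yl]oxy}{[(S)-1-(p-tolylsulfonyl)pentadec-1-yn-4-yl]oxy}silane | CCCCCCCCCCC[C@@H](CC#CS(=O)(=O)c1ccc(C)cc1)O[Si](C(C)C)(C(C)C)O/C=C(OC)/C=C\O[Si](C(C)C)(C(C)C)C(C)C | intermediate (not isolated)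
17 | bicyclic silaketal cycloadduct (target numbering): 5-methoxy-2-(p-tolylsulfonyl)-3-(triisopropylsilyloxy)cyclohexa-1,4-diene, (3R,6S) by CIP (same spatial arrangement as the target), with O–C6 and the oxygen on (S)-C2' of the C1-bound 2-oxytridecyl chain bridged by Si(i-Pr)2 | CCCCCCCCCCC[C@@H](CC1=C(S(=O)(=O)c2ccc(C)cc2)[C@H](O[Si](C(C)C)(C(C)C)C(C)C)C=C(OC)[C@H]1O[Si]3(C(C)C)C(C)C)O3 | intermediate
18 | desulfonylated bicyclic silaketal: (3S,6S)-5-methoxy-3-(triisopropylsilyloxy)cyclohexa-1,4-diene with O–C6 and the oxygen on (S)-C2' bridged by Si(i-Pr)2 | CCCCCCCCCCC[C@@H](CC1=C[C@H](O[Si](C(C)C)(C(C)C)C(C)C)C=C(OC)[C@H]1O[Si]2(C(C)C)C(C)C)O2 | intermediate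
19 | (3S,6S)-6-acetoxy-1-[(S)-2-{[diisopropyl(methyl)silyl]oxy}tridecyl]-5-methoxy-3-(triisopropylsilyloxy)cyclohexa-1,4-diene | CCCCCCCCCCC[C@@H](CC1=C[C@H](O[Si](C(C)C)(C(C)C)C(C)C)C=C(OC)[C@H]1OC(C)=O)O[Si](C)(C(C)C)C(C)C | intermediate
20 | (3S,6S)-6-acetoxy-1-[(S)-2-hydroxytridecyl]-5-methoxy-3-(triisopropylsilyloxy)cyclohexa-1,4-diene | CCCCCCCCCCC[C@@H](CC1=C[C@H](O[Si](C(C)C)(C(C)C)C(C)C)C=C(OC)[C@H]1OC(C)=O)O | intermediate
21 | (R)-1-[(3S,6S)-6-acetoxy-5-methoxy-3-(triisopropylsilyloxy)cyclohexa-1,4-dien-1-yl]tridecan-2-yl acetate | CCCCCCCCCCC[C@H](CC1=C[C@H](O[Si](C(C)C)(C(C)C)C(C)C)C=C(OC)[C@H]1OC(C)=O)OC(C)=O | intermediate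
22 | (R)-1-[(3S,6S)-6-acetoxy-3-hydroxy-5-methoxycyclohexa-1,4-dien-1-yl]tridecan-2-yl acetate | CCCCCCCCCCC[C@H](CC1=C[C@H](O)C=C(OC)[C@H]1OC(C)=O)OC(C)=O | target

**Summary**

Total step count: 13. Longest linear sequence: 10 steps (steps 4–13, from (S)-epichlorohydrin and decylmagnesium bromide).

**Steps most likely to fail**

Step 8. What may go wrong: at the alkoxide stage the triisopropylsilyl group can migrate between the two cis oxygens, which would exchange the roles of the two diene termini. The free dienolate can also attack the alkynyl sulfone at carbon instead of being silylated at oxygen, and the facial bias of the seven‑membered tether rests on a conformational model only. Fallback: the anion is avoided and the tether is installed first. Setting out from 5 and 13, imidazole in CH2Cl2 gives the neutral silaketal-linked cis-cyclobutene F1 (mixed dialkoxysilane formation). Heating it in xylene at about 120 °C in base‑washed glassware brings about thermal conrotatory opening followed by the same tethered Diels–Alder closure. Only the diene isomer with the tether oxygen outside can cyclise, and it gives 17, where the route is rejoined; the isomer with the tether inside is left behind, so this variant trades material for robustness.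

Step 10. What may go wrong: methyllithium may cleave the other Si–O bond or both, so that the two oxygens are not differentiated, or it may react too slowly at the hindered silicon. Fallback: the two hydroxyls are told apart by steric demand instead. Setting out from 18, Bu4NF/AcOH at 0 °C cleaves only the dialkoxysilane and gives the diol F2. Et3SiCl/imidazole at −40 °C silylates the unhindered side‑chain hydroxyl to the C2' triethylsilyl ether F3. Ac2O/DMAP/pyridine acetylates the remaining hindered C6 hydroxyl to the C6 acetate F4. Brief treatment with Bu4NF/AcOH at −20 °C removes the triethylsilyl group and returns the route at 20.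

Step 9. What may go wrong: the basic Grignard reagent may deprotonate the doubly allylic C3–H or C6–H next to the vinyl sulfone and trigger aromatisation by loss of a silyloxy group, or butyl transfer may compete with hydride transfer. Fallback: a bromine atom replaces the sulfone as the traceless activating group. Setting out from 10, NBS with AgNO3 (cat.) in acetone gives (S)-1-bromopentadec-1-yn-4-ol F5, and i-Pr2SiCl2/imidazole gives the chlorosilane F6. This is used in place of 13 under the conditions of step 8 (the less activated bromoalkyne is expected to need about 80 °C for the cycloaddition) and gives the 2-bromo cycloadduct F7. Bromine–lithium exchange with t-BuLi (2 equiv, Et2O, −78 °C) and quenching with MeOH returns the route at 18.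

Further compounds
F1 | step 8 | neutral silaketal-linked cis-cyclobutene from 5 and 13 (one of the two diastereomers formed from racemic 5) | CC(C)[Si](C(C)C)(C(C)C)O[C@H]1C=C(OC)[C@H]1O[Si](C(C)C)(C(C)C)O[C@@H](CCCCCCCCCCC)CC#CS(=O)(=O)c1ccc(C)cc1
F2 | step 10 | (3S,6S)-1-[(S)-2-hydroxytridecyl]-5-methoxy-3-(triisopropylsilyloxy)cyclohexa-1,4-dien-6-ol | CCCCCCCCCCC[C@@H](CC1=C[C@H](O[Si](C(C)C)(C(C)C)C(C)C)C=C(OC)[C@H]1O)O
F3 | step 10 | C2' triethylsilyl ether of F2 | CCCCCCCCCCC[C@@H](CC1=C[C@H](O[Si](C(C)C)(C(C)C)C(C)C)C=C(OC)[C@H]1O)O[Si](CC)(CC)CC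
F4 | step 10 | C6 acetate of F3 | CCCCCCCCCCC[C@@H](CC1=C[C@H](O[Si](C(C)C)(C(C)C)C(C)C)C=C(OC)[C@H]1OC(C)=O)O[Si](CC)(CC)CC
F5 | step 9 | (S)-1-bromopentadec-1-yn-4-ol | CCCCCCCCCCC[C@@H](CC#CBr)O
F6 | step 9 | chloro(diisopropyl)silyl ether of F5 | CCCCCCCCCCC[C@@H](CC#CBr)O[Si](Cl)(C(C)C)C(C)C
F7 | step 9 | 2-bromo analogue of 17 | CCCCCCCCCCC[C@@H](CC1=C(Br)[C@H](O[Si](C(C)C)(C(C)C)C(C)C)C=C(OC)[C@H]1O[Si]2(C(C)C)C(C)C)O2
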